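**Retrosynthetic overview**

1. The nine phenols are unmasked from methyl ethers in the last step; the E-alkene is made by a Heck coupling of a 4-vinylbenzofuran with the 5-bromide of a bis(dihydrobenzofuran).
2. The middle dihydrofuran ring (formed last) comes from a [4+1] annulation of an o-quinone methide, released in the flask from an aryllithium and an O-Boc salicylaldehyde, with a chiral 4-methoxybenzyl sulfonium ylide.
3. Both halves come from one building block, a (2S,3S)-4-bromo-2,3-diaryl-6-methoxy-2,3-dihydrobenzofuran: one portion becomes the aryllithium, another is dehydrogenated with DDQ to the aromatic furan (formed third) and vinylated.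
4. The dihydrofuran ring of this building block (formed second) is made in one operation by insertion of 3-bromo-5-methoxybenzyne into one C–O bond of an enantiopure trans-2,3-diaryloxirane (ring formed first: pterostilbene, triflation, Shi epoxidation).
5. Enabling feature: in the benzo ring of the terminal dihydrobenzofuran (ring D) the fusion bond C3a–C7a lies next to C4, the carbon that links to the middle unit, so C3a≡C7a can be an aryne that a bromine at C4 polarises; and C3 is benzylic to a meta,meta-dioxygenated ring while C2 is benzylic to a para-oxygenated ring that can be switched off as its triflate.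

Key step: step 4

Assumption: the benzylic ylide of isothiocineole is taken to transfer its carbon to an o-quinone methide with the same facial sense as in its epoxidations of aryl aldehydes, the (1R,4R,5R) sulfide being taken as the one that leads to (R,R)-stilbene oxides; on this basis the (1S,4S,5S) sulfide is needed for 2R in step 11, and the other enantiomer would be used if the sense were opposite.

Remark: the oxirane carbon that becomes C2 keeps its spatial arrangement in step 4; its descriptor changes from R to S only because the ranking of its substituents changes.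

**Route**

Step 1
Reactants: 1 2,6-dibromo-4-methoxyphenol
Product: 4 2-bromo-4-methoxy-6-(trimethylsilyl)phenyl trifluoromethanesulfonate, via aryl silyl ether 2 (not isolated), via lithium phenolate 3 (not isolated)
Conditions: (Me3Si)2NH, THF, 70 °C, then evaporation; n-BuLi (1 equiv), THF, −78 °C; Tf2O, −78 °C → rt
Reagents that add atoms: hexamethyldisilazane C[Si](C)(C)N[Si](C)(C)C; trifluoromethanesulfonic anhydride O=S(=O)(OS(=O)(=O)C(F)(F)F)C(F)(F)F
Why: O-silylation, bromine–lithium exchange and retro-Brook (1,3 O→C) silyl migration give the C-silylated phenolate, which is triflated, the standard one-flask route from 2-bromophenols to 2-silylaryl triflate aryne precursors; the second bromine of the symmetrical dibromide survives because only one equivalent of n-BuLi is used.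

Step 2
Reactants: 5 pterostilbene
Product: 6 4-[(E)-2-(3,5-dimethoxyphenyl)ethenyl]phenyl trifluoromethanesulfonate
Conditions: Tf2O, pyridine, CH2Cl2, 0 °C
Reagents that add atoms: trifluoromethanesulfonic anhydride O=S(=O)(OS(=O)(=O)C(F)(F)F)C(F)(F)F
Why: O-sulfonylation of the only free phenol; the triflate makes this aryl ring electron-poor, which stabilises the later epoxide and serves as the regiochemical switch of step 4.

Step 3
Reactants: 6 4-[(E)-2-(3,5-dimethoxyphenyl)ethenyl]phenyl trifluoromethanesulfonate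
Product: 7 4-[(2R,3R)-3-(3,5-dimethoxyphenyl)oxiran-2-yl]phenyl trifluoromethanesulfonate
Conditions: D-fructose-derived Shi ketone (0.3 equiv), KHSO5 (as 2KHSO5·KHSO4·K2SO4), K2CO3, Bu4NHSO4, MeCN/(MeO)2CH2/aqueous Na2B4O7 buffer, 0 °C
Reagents that add atoms: potassium peroxymonosulfate [K+].[O-]S(=O)(=O)OO
Why: Shi epoxidation, in which the chiral dioxirane delivers oxygen to one face of the E-alkene through the spiro transition state (the D-fructose-derived ketone gives R,R epoxides from E-stilbenes), so both stereocentres are set here by the catalyst and the trans geometry comes from the alkene.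

Step 4
Reactants: 4 2-bromo-4-methoxy-6-(trimethylsilyl)phenyl trifluoromethanesulfonate; 7 4-[(2R,3R)-3-(3,5-dimethoxyphenyl)oxiran-2-yl]phenyl trifluoromethanesulfonate
Product: 9 4-[(2S,3S)-4-bromo-3-(3,5-dimethoxyphenyl)-6-methoxy-2,3-dihydro-1-benzofuran-2-yl]phenyl trifluoromethanesulfonate, via aryne 8 (not isolated)
Conditions: CsF, MeCN, 25 °C, slow addition of 4 (2 equiv) to concentrated 7
Reagents that add atoms: none
Why: Proposed new method: fluoride unmasks aryne 8, the oxirane oxygen of 7 adds to the aryne carbon remote from bromine (the future C7a) because the C–Br bond polarises the aryne so that the carbanion develops next to it (the future C3a), and the O-aryl oxiranium then ionises at its 3,5-dimethoxybenzylic C–O bond and the aryl anion collapses onto that carbon. The closest known reaction type is the insertion of benzyne into a C–O bond of styrene oxide to give a 2,3-dihydrobenzofuran, together with the known ring opening of cyclic ethers by arynes through O-aryl oxonium ions. The dihydrofuran ring closes by ring expansion of the oxirane from three to five members: ion-pair collapse of C3a onto C3, a formally 5-endo closure that is open only because the C3–O bond ionises first. C2 is never touched and keeps the configuration set in step 3, whereas C3 is re-formed with retention because the tethered aryl anion reaches the cationic face that oxygen has just left without rotation about C2–C3, and this least-motion product is also the more stable trans isomer. Two selectivities are needed: the orientation of the aryne, secured by the bromine at the future C4, and the choice of the oxirane C–O bond, secured by the electron-poor 4-triflyloxyphenyl ring, which disfavours ionisation at C2.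

Step 5
Reactants: 9 4-[(2S,3S)-4-bromo-3-(3,5-dimethoxyphenyl)-6-methoxy-2,3-dihydro-1-benzofuran-2-yl]phenyl trifluoromethanesulfonate
Product: 11 (2S,3S)-4-bromo-3-(3,5-dimethoxyphenyl)-6-methoxy-2-(4-methoxyphenyl)-2,3-dihydro-1-benzofuran, via cesium phenolate 10 (not isolated)
Conditions: Cs2CO3, DME, 80 °C; then MeI, 25 °C
Reagents that add atoms: iodomethane CI
Why: carbonate-mediated S–O cleavage of the aryl triflate and Williamson methylation of the cesium phenolate in the same flask remove the switch group; neither stereocentre is acidic enough to be touched.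

Step 6
Reactants: 11 (2S,3S)-4-bromo-3-(3,5-dimethoxyphenyl)-6-methoxy-2-(4-methoxyphenyl)-2,3-dihydro-1-benzofuran
Product: 12 4-bromo-3-(3,5-dimethoxyphenyl)-6-methoxy-2-(4-methoxyphenyl)-1-benzofuran
Conditions: DDQ, 1,4-dioxane, 100 °C
Reagents that add atoms: none
Why: DDQ dehydrogenation (hydride abstraction from C2, which is stabilised by the ring oxygen and the 4-methoxyphenyl group, then loss of the C3 proton) aromatises the furan ring; the two stereocentres are erased on purpose in this portion.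

Step 7
Reactants: 12 4-bromo-3-(3,5-dimethoxyphenyl)-6-methoxy-2-(4-methoxyphenyl)-1-benzofuran
Product: 13 3-(3,5-dimethoxyphenyl)-4-ethenyl-6-methoxy-2-(4-methoxyphenyl)-1-benzofuran
Conditions: Bu3SnCH=CH2, Pd(PPh3)4, toluene, 110 °C
Reagents that add atoms: tributyl(vinyl)stannane C=C[Sn](CCCC)(CCCC)CCCC
Why: Stille coupling of the aryl bromide under neutral conditions installs the vinyl group that becomes one half of the E-alkene.

Step 8
Reactants: 14 5-bromo-2-hydroxybenzaldehyde
Product: 15 4-bromo-2-formylphenyl tert-butyl carbonate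
Conditions: Boc2O, i-Pr2NEt, DMAP (cat.), THF, 0 °C → rt
Reagents that add atoms: di-tert-butyl dicarbonate CC(C)(C)OC(=O)OC(=O)OC(C)(C)C
Why: O-acylation of the phenol gives the aryl carbonate that later shifts to the benzylic oxygen and leaves to release the o-quinone methide.

Step 9
Reactants: 16 (S)-limonene
Product: 17 (1S,4S,5S)-isothiocineole
Conditions: S8, γ-terpinene, neat, 110 °C; distillation
Reagents that add atoms: sulfur S1SSSSSSS1
Why: known one-step radical addition of sulfur across both alkenes of limonene with hydrogen transfer from γ-terpinene; the limonene stereocentre becomes a bridgehead and fixes the other two centres of the bicycle.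

Step 10
Reactants: 17 (1S,4S,5S)-isothiocineole
Product: 18 (1S,4S,5S)-6-(4-methoxybenzyl)-4,7,7-trimethyl-6-thiabicyclo[3.2.1]octan-6-ium trifluoromethanesulfonate
Conditions: 4-MeOC6H4CH2Br, LiOSO2CF3, CH2Cl2/H2O, 25 °C
Reagents that add atoms: 4-methoxybenzyl bromide COc1ccc(CBr)cc1; lithium trifluoromethanesulfonate [Li+].[O-]S(=O)(=O)C(F)(F)F
Why: S-alkylation of the sulfide on its less hindered lone pair with exchange to the non-nucleophilic triflate counter-ion gives a single, storable sulfonium salt.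

Step 11
Reactants: 11 (2S,3S)-4-bromo-3-(3,5-dimethoxyphenyl)-6-methoxy-2-(4-methoxyphenyl)-2,3-dihydro-1-benzofuran; 15 4-bromo-2-formylphenyl tert-butyl carbonate; 18 (1S,4S,5S)-6-(4-methoxybenzyl)-4,7,7-trimethyl-6-thiabicyclo[3.2.1]octan-6-ium trifluoromethanesulfonate
Product: 23 (2R,3R)-5-bromo-3-[(2S,3S)-3-(3,5-dimethoxyphenyl)-6-methoxy-2-(4-methoxyphenyl)-2,3-dihydro-1-benzofuran-4-yl]-2-(4-methoxyphenyl)-2,3-dihydro-1-benzofuran, via aryllithium 19 (not isolated), via sulfonium ylide 20 (not isolated), via phenolate carbonate 21 (not isolated), via o-quinone methide 22 (not isolated)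
Conditions: 11, n-BuLi, THF, −78 °C; then 15, −78 → −40 °C; then ylide 20 (from 18, LiN(SiMe3)2, THF, −78 °C), −78 → 0 °C
Reagents that add atoms: none
Why: bromine–lithium exchange and addition of 19 to the aldehyde of 15 are followed by the known carbonate shift from the phenol to the benzylic oxygen and 1,4-elimination to o-quinone methide 22, which undergoes the known sulfonium-ylide [4+1] annulation (conjugate addition of 20 at the exocyclic carbon, then 5-exo-tet closure by the phenolate with loss of sulfide 17), the chiral sulfide fixing the face of the ylide carbon (C2, 2R, as in its Corey–Chaykovsky epoxidations) and the anti betaine giving the trans ring, so that C3 follows as 3R.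

Step 12
Reactants: 23 (2R,3R)-5-bromo-3-[(2S,3S)-3-(3,5-dimethoxyphenyl)-6-methoxy-2-(4-methoxyphenyl)-2,3-dihydro-1-benzofuran-4-yl]-2-(4-methoxyphenyl)-2,3-dihydro-1-benzofuran; 13 3-(3,5-dimethoxyphenyl)-4-ethenyl-6-methoxy-2-(4-methoxyphenyl)-1-benzofuran
Product: 24 nonamethyl ether of the target with the E-alkene
Conditions: Pd(OAc)2, P(o-tol)3, Et3N, DMF, 110 °C
Reagents that add atoms: none
Why: Mizoroki–Heck reaction in which the arylpalladium species adds to the terminal vinyl carbon and syn β-hydride elimination gives the E-stilbene; no stereocentre is involved.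

Step 13
Reactants: 24 nonamethyl ether of the target with the E-alkene
Product: 25 CNP0135983.1 (target)
Conditions: BBr3 (excess), CH2Cl2, −78 → 0 °C; then MeOH/H2O
Reagents that add atoms: none
Why: Lewis-acid O-demethylation (bromide attacks the methyl groups of the boron-complexed aryl methyl ethers) frees all nine phenols; both dihydrofuran rings are already the thermodynamic trans isomers should a C2–O bond ionise reversibly.

**Compound list**

1 | 2,6-dibromo-4-methoxyphenol | COc1cc(Br)c(O)c(Br)c1 | starting material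
2 | (2,6-dibromo-4-methoxyphenoxy)trimethylsilane | COc1cc(Br)c(O[Si](C)(C)C)c(Br)c1 | intermediate
3 | lithium 2-bromo-4-methoxy-6-(trimethylsilyl)phenolate | COc1cc(Br)c([O-])c([Si](C)(C)C)c1.[Li+] | intermediate
4 | 2-bromo-4-methoxy-6-(trimethylsilyl)phenyl trifluoromethanesulfonate | COc1cc(Br)c(OS(=O)(=O)C(F)(F)F)c([Si](C)(C)C)c1 | intermediate
5 | pterostilbene, 4-[(E)-2-(3,5-dimethoxyphenyl)ethenyl]phenol | COc1cc(/C=C/c2ccc(O)cc2)cc(OC)c1 | starting material
6 | 4-[(E)-2-(3,5-dimethoxyphenyl)ethenyl]phenyl trifluoromethanesulfonate | COc1cc(/C=C/c2ccc(OS(=O)(=O)C(F)(F)F)cc2)cc(OC)c1 | intermediate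
7 | 4-[(2R,3R)-3-(3,5-dimethoxyphenyl)oxiran-2-yl]phenyl trifluoromethanesulfonate (trans) | COc1cc(cc(OC)c1)[C@H]1O[C@@H]1c1ccc(OS(=O)(=O)C(F)(F)F)cc1 | intermediate
8 | 3-bromo-5-methoxybenzyne | COC1=CC#CC(Br)=C1 | intermediate
9 | 4-[(2S,3S)-4-bromo-3-(3,5-dimethoxyphenyl)-6-methoxy-2,3-dihydro-1-benzofuran-2-yl]phenyl trifluoromethanesulfonate (trans) | Brc1cc(OC)cc2c1[C@H](c1cc(OC)cc(OC)c1)[C@@H](c1ccc(OS(=O)(=O)C(F)(F)F)cc1)O2 | intermediate
10 | cesium 4-[(2S,3S)-4-bromo-3-(3,5-dimethoxyphenyl)-6-methoxy-2,3-dihydro-1-benzofuran-2-yl]phenolate | Brc1cc(OC)cc2c1[C@H](c1cc(OC)cc(OC)c1)[C@@H](c1ccc([O-])cc1)O2.[Cs+] | intermediate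
11 | (2S,3S)-4-bromo-3-(3,5-dimethoxyphenyl)-6-methoxy-2-(4-methoxyphenyl)-2,3-dihydro-1-benzofuran (trans) | Brc1cc(OC)cc2c1[C@H](c1cc(OC)cc(OC)c1)[C@@H](c1ccc(OC)cc1)O2 | intermediate
12 | 4-bromo-3-(3,5-dimethoxyphenyl)-6-methoxy-2-(4-methoxyphenyl)-1-benzofuran | Brc1cc(OC)cc2oc(-c3ccc(OC)cc3)c(-c3cc(OC)cc(OC)c3)c12 | intermediate
13 | 3-(3,5-dimethoxyphenyl)-4-ethenyl-6-methoxy-2-(4-methoxyphenyl)-1-benzofuran | C=Cc1cc(OC)cc2oc(-c3ccc(OC)cc3)c(-c3cc(OC)cc(OC)c3)c12 | intermediate
14 | 5-bromo-2-hydroxybenzaldehyde | O=Cc1cc(Br)ccc1O | starting material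
15 | 4-bromo-2-formylphenyl tert-butyl carbonate | O=Cc1cc(Br)ccc1OC(=O)OC(C)(C)C | intermediate
16 | (S)-limonene | CC1=CC[C@H](CC1)C(C)=C | starting material
17 | (1S,4S,5S)-isothiocineole, (1S,4S,5S)-4,7,7-trimethyl-6-thiabicyclo[3.2.1]octane | C[C@H]1CC[C@H]2C[C@@H]1SC2(C)C | intermediate
18 | (1S,4S,5S)-6-(4-methoxybenzyl)-4,7,7-trimethyl-6-thiabicyclo[3.2.1]octan-6-ium trifluoromethanesulfonate (single sulfonium diastereomer, benzyl on the less hindered lone pair; sulfur configuration not written in the SMILES) | C[C@H]1CC[C@H]2C[C@@H]1[S+](Cc1ccc(OC)cc1)C2(C)C.[O-]S(=O)(=O)C(F)(F)F | intermediate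
19 | [(2S,3S)-3-(3,5-dimethoxyphenyl)-6-methoxy-2-(4-methoxyphenyl)-2,3-dihydro-1-benzofuran-4-yl]lithium | [Li]c1cc(OC)cc2c1[C@H](c1cc(OC)cc(OC)c1)[C@@H](c1ccc(OC)cc1)O2 | intermediate
20 | 4-methoxybenzylide of sulfonium salt 18 | C[C@H]1CC[C@H]2C[C@@H]1[S+]([CH-]c1ccc(OC)cc1)C2(C)C | intermediate
21 | lithium 4-bromo-2-{[(tert-butoxycarbonyl)oxy][(2S,3S)-3-(3,5-dimethoxyphenyl)-6-methoxy-2-(4-methoxyphenyl)-2,3-dihydro-1-benzofuran-4-yl]methyl}phenolate (both epimers at the carbinol carbon) | [Li+].[O-]c1ccc(Br)cc1C(OC(=O)OC(C)(C)C)c1cc(OC)cc2c1[C@H](c1cc(OC)cc(OC)c1)[C@@H](c1ccc(OC)cc1)O2 | intermediate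
22 | 4-bromo-6-{[(2S,3S)-3-(3,5-dimethoxyphenyl)-6-methoxy-2-(4-methoxyphenyl)-2,3-dihydro-1-benzofuran-4-yl]methylidene}cyclohexa-2,4-dien-1-one | O=C1C=CC(Br)=CC1=Cc1cc(OC)cc2c1[C@H](c1cc(OC)cc(OC)c1)[C@@H](c1ccc(OC)cc1)O2 | intermediate
23 | (2R,3R)-5-bromo-3-[(2S,3S)-3-(3,5-dimethoxyphenyl)-6-methoxy-2-(4-methoxyphenyl)-2,3-dihydro-1-benzofuran-4-yl]-2-(4-methoxyphenyl)-2,3-dihydro-1-benzofuran (both rings trans) | Brc1ccc2c(c1)[C@@H](c1cc(OC)cc3c1[C@H](c1cc(OC)cc(OC)c1)[C@@H](c1ccc(OC)cc1)O3)[C@H](c1ccc(OC)cc1)O2 | intermediate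
24 | 4-[(E)-2-{(2R,3R)-3-[(2S,3S)-3-(3,5-dimethoxyphenyl)-6-methoxy-2-(4-methoxyphenyl)-2,3-dihydro-1-benzofuran-4-yl]-2-(4-methoxyphenyl)-2,3-dihydro-1-benzofuran-5-yl}ethenyl]-3-(3,5-dimethoxyphenyl)-6-methoxy-2-(4-methoxyphenyl)-1-benzofuran (nonamethyl ether of the target) | COc1ccc(-c2oc3cc(OC)cc(/C=C/c4ccc5c(c4)[C@@H](c4cc(OC)cc6c4[C@H](c4cc(OC)cc(OC)c4)[C@@H](c4ccc(OC)cc4)O6)[C@H](c4ccc(OC)cc4)O5)c3c2-c2cc(OC)cc(OC)c2)cc1 | intermediate
25 | CNP0135983.1: the nonaphenol with a (2R,3R) middle and a (2S,3S) terminal trans-dihydrobenzofuran and an E-alkene | Oc1ccc(-c2oc3cc(O)cc(/C=C/c4ccc5c(c4)[C@@H](c4cc(O)cc6c4[C@H](c4cc(O)cc(O)c4)[C@@H](c4ccc(O)cc4)O6)[C@H](c4ccc(O)cc4)O5)c3c2-c2cc(O)cc(O)c2)cc1 | target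

**Step count and risks**

Total step count: 13. Longest linear sequence: 8 steps (5 → 6 → 7 → 9 → 11 → 12 → 13 → 24 → 25).

Steps most likely to fail:

1. Step 4, the step that carries the label.
   - What may go wrong: the hindered, weakly basic oxirane oxygen may capture the aryne too slowly, so that aryne self-reaction or fluoride addition wins; the aryl anion may be protonated or lose bromide before ring closure; the wrong C–O bond may ionise; rotation before collapse may leak to the cis ring.
   - Fallback (known chemistry, sets out from 4 and comes back at 11): aryne 8 is generated from 4 with CsF in N,N-dimethylformamide, whose C=O bond it inserts into with the same bromine-controlled orientation, and aqueous work-up gives 2-bromo-6-hydroxy-4-methoxybenzaldehyde F1. Addition of 3,5-(MeO)2C6H3MgBr gives 3-bromo-2-[(3,5-dimethoxyphenyl)(hydroxy)methyl]-5-methoxyphenol F2. p-Toluenesulfinic acid exchanges the benzylic hydroxyl to give 3-bromo-2-[(3,5-dimethoxyphenyl)(4-methylbenzenesulfonyl)methyl]-5-methoxyphenol F3. Cs2CO3 then releases the o-quinone methide, which undergoes the sulfonium-ylide [4+1] annulation with the ylide of (1R,4R,5R)-6-(4-methoxybenzyl)-4,7,7-trimethyl-6-thiabicyclo[3.2.1]octan-6-ium trifluoromethanesulfonate F4 (made as in step 10 from the commercial (1R,4R,5R) sulfide) to give 11 directly, with its 4-methoxyphenyl group already in place.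

2. Step 11.
   - What may go wrong: the facial bias of the neighbouring stereocentres of 19 at the exocyclic carbon of 22 may oppose the reagent control of the chiral ylide and erode the diastereoselectivity at C3; the ylide may also be consumed by the carbonate before the o-quinone methide is released.
   - Fallback (sets out from 11 and comes back at 23, forming the C2–C3 bond instead): 14 is O-alkylated with 4-methoxybenzyl chloride and K2CO3 to 5-bromo-2-[(4-methoxybenzyl)oxy]benzaldehyde F5. Lithiated 11 adds to it to give the diarylmethanol F6, which is oxidised with Dess–Martin periodinane to the diaryl ketone F7 and condensed with hydrazine to the hydrazone F8. MnO2 gives the diaryldiazomethane F9, and Rh2(PTAD)4 (PTAD = N-phthaloyl-(1-adamantyl)glycinate; the enantiomer that sets C3 as R) effects the known enantioselective intramolecular C–H insertion of the donor/donor carbene into the benzylic ether C–H bond to give the cis (2S,3R) dihydrobenzofuran F10. Trifluoroacetic acid in CH2Cl2 epimerises the 4-methoxybenzylic C2 to the trans isomer 23.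

3. Step 13.
   - What may go wrong: the Lewis acid may ionise a C2–O bond, followed by Friedel–Crafts capture by a neighbouring arene, or HBr may add to or cyclise onto the stilbene, before all nine ethers are cleaved.
   - Fallback (sets out from 23 and 12 and comes back at 25, exchanging methyl for acetyl before the alkene exists): BBr3 converts 23 to its pentaphenol F11 and 12 to its tetraphenol F13. Ac2O/pyridine gives the pentaacetate F12 and the tetraacetate F14. Stille vinylation of F14 as in step 7 gives the vinyl tetraacetate F15. Heck coupling of F12 with F15 (Pd(OAc)2, P(o-tol)3, NaOAc, DMF) gives the nonaacetate F16, and K2CO3 in methanol at room temperature removes the acetates to give 25.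

Further compounds
F1 | step 4 | 2-bromo-6-hydroxy-4-methoxybenzaldehyde | COc1cc(O)c(C=O)c(Br)c1
F2 | step 4 | 3-bromo-2-[(3,5-dimethoxyphenyl)(hydroxy)methyl]-5-methoxyphenol | COc1cc(O)c(C(O)c2cc(OC)cc(OC)c2)c(Br)c1
F3 | step 4 | 3-bromo-2-[(3,5-dimethoxyphenyl)(4-methylbenzenesulfonyl)methyl]-5-methoxyphenol | COc1cc(O)c(C(c2cc(OC)cc(OC)c2)S(=O)(=O)c2ccc(C)cc2)c(Br)c1
F4 | step 4 | (1R,4R,5R)-6-(4-methoxybenzyl)-4,7,7-trimethyl-6-thiabicyclo[3.2.1]octan-6-ium trifluoromethanesulfonate | C[C@@H]1CC[C@@H]2C[C@H]1[S+](Cc1ccc(OC)cc1)C2(C)C.[O-]S(=O)(=O)C(F)(F)F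
F5 | step 11 | 5-bromo-2-[(4-methoxybenzyl)oxy]benzaldehyde | COc1ccc(COc2ccc(Br)cc2C=O)cc1
F6 | step 11 | {5-bromo-2-[(4-methoxybenzyl)oxy]phenyl}[(2S,3S)-3-(3,5-dimethoxyphenyl)-6-methoxy-2-(4-methoxyphenyl)-2,3-dihydro-1-benzofuran-4-yl]methanol | COc1ccc(COc2ccc(Br)cc2C(O)c2cc(OC)cc3c2[C@H](c2cc(OC)cc(OC)c2)[C@@H](c2ccc(OC)cc2)O3)cc1
F7 | step 11 | {5-bromo-2-[(4-methoxybenzyl)oxy]phenyl}[(2S,3S)-3-(3,5-dimethoxyphenyl)-6-methoxy-2-(4-methoxyphenyl)-2,3-dihydro-1-benzofuran-4-yl]methanone | COc1ccc(COc2ccc(Br)cc2C(=O)c2cc(OC)cc3c2[C@H](c2cc(OC)cc(OC)c2)[C@@H](c2ccc(OC)cc2)O3)cc1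
F8 | step 11 | hydrazone of ketone F7 | COc1ccc(COc2ccc(Br)cc2C(=NN)c2cc(OC)cc3c2[C@H](c2cc(OC)cc(OC)c2)[C@@H](c2ccc(OC)cc2)O3)cc1
F9 | step 11 | diaryldiazomethane from hydrazone F8 | COc1ccc(COc2ccc(Br)cc2C(=[N+]=[N-])c2cc(OC)cc3c2[C@H](c2cc(OC)cc(OC)c2)[C@@H](c2ccc(OC)cc2)O3)cc1
F10 | step 11 | (2S,3R)-5-bromo-3-[(2S,3S)-3-(3,5-dimethoxyphenyl)-6-methoxy-2-(4-methoxyphenyl)-2,3-dihydro-1-benzofuran-4-yl]-2-(4-methoxyphenyl)-2,3-dihydro-1-benzofuran (cis in the new ring) | Brc1ccc2c(c1)[C@@H](c1cc(OC)cc3c1[C@H](c1cc(OC)cc(OC)c1)[C@@H](c1ccc(OC)cc1)O3)[C@@H](c1ccc(OC)cc1)O2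
F11 | step 13 | pentaphenol of 23 | Brc1ccc2c(c1)[C@@H](c1cc(O)cc3c1[C@H](c1cc(O)cc(O)c1)[C@@H](c1ccc(O)cc1)O3)[C@H](c1ccc(O)cc1)O2
F12 | step 13 | pentaacetate of F11 | Brc1ccc2c(c1)[C@@H](c1cc(OC(C)=O)cc3c1[C@H](c1cc(OC(C)=O)cc(OC(C)=O)c1)[C@@H](c1ccc(OC(C)=O)cc1)O3)[C@H](c1ccc(OC(C)=O)cc1)O2
F13 | step 13 | tetraphenol of 12 | Brc1cc(O)cc2oc(-c3ccc(O)cc3)c(-c3cc(O)cc(O)c3)c12
F14 | step 13 | tetraacetate of F13 | Brc1cc(OC(C)=O)cc2oc(-c3ccc(OC(C)=O)cc3)c(-c3cc(OC(C)=O)cc(OC(C)=O)c3)c12
F15 | step 13 | 4-ethenyl tetraacetate from F14 | C=Cc1cc(OC(C)=O)cc2oc(-c3ccc(OC(C)=O)cc3)c(-c3cc(OC(C)=O)cc(OC(C)=O)c3)c12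
F16 | step 13 | nonaacetate of 25 | CC(=O)Oc1ccc(-c2oc3cc(OC(C)=O)cc(/C=C/c4ccc5c(c4)[C@@H](c4cc(OC(C)=O)cc6c4[C@H](c4cc(OC(C)=O)cc(OC(C)=O)c4)[C@@H](c4ccc(OC(C)=O)cc4)O6)[C@H](c4ccc(OC(C)=O)cc4)O5)c3c2-c2cc(OC(C)=O)cc(OC(C)=O)c2)cc1
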